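The trap is to count enzyme as a reagent, and to fear that a bigger charge takes starting material out of play.

the same everywhere: starting material 0.050 M
- dawn: second substrate 0.013 M; enzyme 5 µM; run made earlier
- dusk: second substrate 0.019 M; enzyme 5 µM; run made earlier
- flask: second substrate 0.0250 M; enzyme 5.0 µM

| run | time / h | target / % |
|---|---|---|
| dawn | 0.500 | 83.0 |
| dawn | 1.00 | 98.1 |
| dawn | 1.50 | 100.1 |
| dawn | 2.00 | 99.1 |
| dawn | 2.50 | 99.4 |
| dawn | 3.00 | 100.1 |
| dawn | 4.00 | 100.4 |
| dusk | 0.200 | 43.9 |
| dusk | 0.500 | 82.4 |
| dusk | 1.00 | 96.9 |
| dusk | 1.50 | 98.9 |
| dusk | 2.00 | 100.6 |
| dusk | 3.00 | 99.4 |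
| dusk | 4.00 | 100.1 |

(each reading ± 0.5 percentage points)

- the numbers in the tables scatter by 0.5 percentage points (one standard deviation)
- on the list of suspects stand: starting material + enzyme <-> complex A; complex A -> enzyme + target; second substrate + enzyme <-> complex B; complex B -> enzyme + second product
- no earlier run changes the charge of enzyme; that part of a forecast is a guess

* factor on the rate of making target when 20% of the starting material are converted if enzyme is charged twice over
* factor on the rate when 20% of the starting material are converted if enzyme is charged at 50 µM instead

Here is my own reckoning, in slow motion, on the suspected steps. In the first instants free enzyme meets both substrates, and complex A and complex B form. The hold-up share in this flask is 0.0125%, the enzyme charged over the starting material left at 20% conversion. Even with every enzyme bound, [starting material] barely moves.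

Then comes the middle. The dusk run reads 43.9% at 0.200 h, which gives a pseudo-first-order constant near 2.89 h⁻¹. At 20% conversion in that run, that means a turnover frequency of about 23100 h⁻¹ per enzyme. One cycle takes about 0.156 s, far shorter than the time to that first reading. So the complexes keep step with the falling substrates. Dawn and dusk read 83.0% and 82.4% at 0.500 h, so the change in second substrate shows little at that reading.

Both substrates meet the same free enzyme, so the charge cancels from the ratio of their rates. More enzyme should run the same path faster. At 4.00 h, dawn and dusk read 100.4% and 100.1% target, and on the suspected steps the enzyme should come back free.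

So I expect 2 for the double charge and 10.0 for 50 µM. At 50 µM the hold-up share is 0.125%, far below one. A run that showed this share near one could bend these factors.

The forecast says 2 (from 1.8 to 2.1) and 10 (from 7.5 to 10.5), since “every rate scales with total enzyme”.

The flask gives 2.00 and 10.0.

    starting material + enzyme ⇌ complex A (K = 650 M⁻¹, k = 260 M⁻¹ s⁻¹)
    complex A → enzyme + target (k = 25.0 s⁻¹)
    second substrate + enzyme ⇌ complex B (K = 23.0 M⁻¹, k = 3400 M⁻¹ s⁻¹)
    complex B → enzyme + second product (k = 29.0 s⁻¹)

In the flask at 0.300 h, complex A holds 16.4% of the enzyme charged, with 41.0% of the starting material left. Rescaled to that moment, the hold-up share is 0.0244%. Complex A therefore ties up 0.00400% of the starting material left in the flask.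

(Readings and results come from a simulation from invented constants; scatter was added.)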